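**Retrosynthetic overview**
1. Last bond: lactone carbonyl carbon C-2 to the methyl-bearing ring carbon C-3 of the furan-2,4-dione (tetronic acid) ring. Enabling feature: C-3 is the α-carbon of the C-4 carbonyl and the ring oxygen O-1 sits on the adjacent C-5, so an aryl carbonate on O-1 of an open-chain (Z)-2-oxy-enone (an ethyl ketone) holds its carbonyl carbon five atoms from the enolisable CH2; C-acylation closes the ring and frees the acid without any protecting group.
2. The enol carbonate is generated in the same flask from an acyclic β-(4-nitrophenoxycarbonyloxy) α-diazo ketone by a Rh-catalysed 1,2-carbonate shift, in which both carbinol epimers converge on the (Z)-alkene. The diazo ketone comes from the C20 aldehyde, 1-diazobutan-2-one and 4-nitrophenyl chloroformate.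
3. C20 aldehyde: sp3–sp2 B-alkyl Suzuki–Miyaura coupling of a (Z)-vinyl iodide with the borane of (2S)-N-methoxy-N,2-dimethylpent-4-enamide (stereocentre from an Evans allylation), then reduction.
4. Vinyl iodide: (Z)-selective iodo-Wittig reaction on an aldehyde whose (E)-alkene comes from a Johnson–Claisen rearrangement; the furan is bought as 2-(furan-3-yl)ethanol.
5. Ring order: the furan is present from the start; the furan-2,4-dione ring is the only ring formed, in the last step.

Key step: step 12

Remark: the carbinol centres made in steps 2 and 11 are erased in steps 3 and 12, so they are carried as mixtures and drawn without configuration.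

Step 1
Reactants: 1 2-(furan-3-yl)ethan-1-ol
Product: 2 3-(2-bromoethyl)furan
Conditions: CBr4, PPh3, CH2Cl2, 0 °C
Reagents that add atoms: tetrabromomethane, BrC(Br)(Br)Br
Why: Appel reaction, whose neutral conditions should convert the primary alcohol into the bromide without harm to the acid-sensitive furan.

Step 2
Reactants: 2 3-(2-bromoethyl)furan; 3 2-methylprop-2-enal
Product: 5 5-(furan-3-yl)-2-methylpent-1-en-3-ol (racemic), via Grignard reagent 4 (not isolated)
Conditions: Mg, THF, 40 °C; then 3, −78 → 0 °C; aq. NH4Cl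
Reagents that add atoms: none
Why: Grignard 1,2-addition to the enal should give the secondary allylic alcohol, whose carbinol centre is formed racemic and is erased in step 3.

Step 3
Reactants: 5 5-(furan-3-yl)-2-methylpent-1-en-3-ol
Product: 6 ethyl (4E)-7-(furan-3-yl)-4-methylhept-4-enoate
Conditions: MeC(OEt)3, EtCO2H (cat.), 140 °C, removal of EtOH
Reagents that add atoms: triethyl orthoacetate, CCOC(C)(OCC)OCC
Why: Johnson–Claisen rearrangement, in which the chair transition state with the 2-(furan-3-yl)ethyl group equatorial should deliver the (E)-trisubstituted alkene.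

Step 4
Reactants: 6 ethyl (4E)-7-(furan-3-yl)-4-methylhept-4-enoate
Product: 7 (4E)-7-(furan-3-yl)-4-methylhept-4-enal
Conditions: i-Bu2AlH, CH2Cl2, −78 °C; aq. potassium sodium tartrate
Reagents that add atoms: none
Why: partial reduction of an ester with i-Bu2AlH, where the aluminium hemiacetal is stable at −78 °C and releases the aldehyde only on work-up.

Step 5
Reactants: 7 (4E)-7-(furan-3-yl)-4-methylhept-4-enal
Product: 8 3-[(3E,7Z)-8-iodo-4-methylnona-3,7-dien-1-yl]furan
Conditions: [Ph3PEt]I, n-BuLi, THF, 23 °C; I2, −78 °C; NaN(SiMe3)2, −20 °C; then 7, −78 → −20 °C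
Reagents that add atoms: ethyltriphenylphosphonium iodide, CC[P+](c1ccccc1)(c1ccccc1)c1ccccc1.[I-]; iodine, II
Why: Wittig iodo-olefination of the Stork–Zhao type, in which the non-stabilised α-iodo ylide reacts under kinetic control and should place iodine cis to the chain to give the (Z)-vinyl iodide.

Step 6
Reactants: 9 (4R)-4-benzyl-3-propanoyl-1,3-oxazolidin-2-one
Product: 11 (4R)-4-benzyl-3-[(2S)-2-methylpent-4-enoyl]-1,3-oxazolidin-2-one, via sodium enolate 10 (not isolated)
Conditions: NaN(SiMe3)2, THF, −78 °C; allyl iodide, −78 → −45 °C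
Reagents that add atoms: allyl iodide, C=CCI
Why: Evans asymmetric alkylation, in which the chelated (Z)-sodium enolate is allylated on the face opposite the benzyl group and so sets the (2S) centre, the only stereocentre of the target.

Step 7
Reactants: 11 (4R)-4-benzyl-3-[(2S)-2-methylpent-4-enoyl]-1,3-oxazolidin-2-one
Product: 12 (2S)-N-methoxy-N,2-dimethylpent-4-enamide
Conditions: MeNH(OMe)·HCl, AlMe3, CH2Cl2, 0 → 23 °C
Reagents that add atoms: N,O-dimethylhydroxylamine hydrochloride, CNOC.Cl
Why: Weinreb transamination, in which the aluminium amide attacks the exocyclic imide carbonyl under non-basic conditions that should leave the α-stereocentre untouched.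

Step 8
Reactants: 12 (2S)-N-methoxy-N,2-dimethylpent-4-enamide; 8 3-[(3E,7Z)-8-iodo-4-methylnona-3,7-dien-1-yl]furan
Product: 14 (2S,6Z,10E)-13-(furan-3-yl)-N-methoxy-N,2,6,10-tetramethyltrideca-6,10-dienamide, via alkylborane 13 (not isolated)
Conditions: 9-BBN-H, THF, 23 °C; then 8, PdCl2(dppf) (5 mol %), AsPh3, Cs2CO3, DMF–H2O, 23 °C
Reagents that add atoms: none
Why: anti-Markovnikov hydroboration followed by B-alkyl Suzuki–Miyaura coupling, which proceeds with retention of the vinyl iodide geometry and so should fix the (Z)-trisubstituted alkene.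

Step 9
Reactants: 14 (2S,6Z,10E)-13-(furan-3-yl)-N-methoxy-N,2,6,10-tetramethyltrideca-6,10-dienamide
Product: 15 (2S,6Z,10E)-13-(furan-3-yl)-2,6,10-trimethyltrideca-6,10-dienal
Conditions: i-Bu2AlH, THF, −78 °C; aq. potassium sodium tartrate
Reagents that add atoms: none
Why: Weinreb amide reduction, which stops at the chelated hemiaminal so that the α-branched aldehyde is released only on cold work-up and should keep its configuration.

Step 10
Reactants: 16 propanoyl chloride
Product: 17 1-diazobutan-2-one
Conditions: Me3SiCHN2, THF–MeCN, 0 °C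
Reagents that add atoms: (trimethylsilyl)diazomethane, C[Si](C)(C)C=[N+]=[N-]
Why: C-acylation of the silyl diazomethane with loss of Me3SiCl, a diazoketone synthesis of the Arndt–Eistert type.

Step 11
Reactants: 17 1-diazobutan-2-one; 15 (2S,6Z,10E)-13-(furan-3-yl)-2,6,10-trimethyltrideca-6,10-dienal
Product: 20 (6S,10Z,14E)-4-diazo-17-(furan-3-yl)-6,10,14-trimethyl-3-oxoheptadeca-10,14-dien-5-yl 4-nitrophenyl carbonate (both C-5 epimers), via lithiated diazoketone 18 (not isolated), via lithium aldolate 19 (not isolated)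
Conditions: LiN(i-Pr)2, THF, −78 °C; then 15, −78 °C; then 4-O2NC6H4OC(O)Cl, −78 → −40 °C
Reagents that add atoms: 4-nitrophenyl chloroformate, O=C(Cl)Oc1ccc(cc1)[N+](=O)[O-]
Why: aldol-type addition of the C-lithiated acyldiazomethane to the aldehyde with O-acylation of the aldolate in the same flask, which should forestall retro-aldol cleavage; the new carbinol centre is not controlled and both epimers are used.

Step 12
Reactants: 20 (6S,10Z,14E)-4-diazo-17-(furan-3-yl)-6,10,14-trimethyl-3-oxoheptadeca-10,14-dien-5-yl 4-nitrophenyl carbonate (both C-5 epimers)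
Product: 22 (5Z)-5-[(2S,6Z,10E)-13-(furan-3-yl)-2,6,10-trimethyltrideca-6,10-dien-1-ylidene]-4-hydroxy-3-methylfuran-2(5H)-one, via (Z)-enol carbonate 21 (not isolated)
Conditions: Rh2(OAc)4 (1 mol %), CH2Cl2, 23 °C; then MgBr2·OEt2, i-Pr2NEt, 0 → 23 °C; 1 M HCl work-up
Reagents that add atoms: none
Why: Proposed new method: Rh2(OAc)4 should turn either epimer of 20 into the same rhodium carbene, whose neighbouring carbonate C=O oxygen bridges to the carbene carbon and is handed over as the carbinol C–O bond breaks (a 1,2-acyloxy shift, known for β-acyloxy α-diazo carbonyl compounds), so that both epimers converge on the (Z)-enol carbonate 21; MgBr2·OEt2 and i-Pr2NEt should then enolise the ethyl ketone, the only α-position of 21 that still carries hydrogen, and the enolate carbon adds to the carbonate carbonyl and expels 4-nitrophenoxide, which forms the bond between the lactone carbonyl carbon and the methyl-bearing ring carbon and closes the ring. The closest known reaction types are the Lacey–Dieckmann closure of tetronic acids and the MgBr2/amine soft-enolisation C-acylation of ketones with activated aryl esters; the new elements are the enol carbonate as internal acyl donor and the coupling of both events in one flask. The furan-2,4-dione ring, the only ring formed, closes in the 5-(enolendo)-exo-trig mode on the carbonate carbonyl. No stereocentre is created: the (Z) geometry of the exocyclic alkene is set in the 1,2-shift by the secondary alkyl group, which turns away from the propanoyl group, and the chain stereocentre is not touched. The step needs C- instead of O-acylation and loss of the external leaving group instead of the ring oxygen: the tightly O-bound magnesium enolate secures the first, and 4-nitrophenoxide, a much weaker base than the dienolate oxygen of the ring, secures the second.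

**Compound list**
1 | 2-(furan-3-yl)ethan-1-ol | OCCc1ccoc1 | starting material
2 | 3-(2-bromoethyl)furan | BrCCc1ccoc1 | intermediate
3 | 2-methylprop-2-enal (methacrolein) | CC(=C)C=O | starting material
4 | [2-(furan-3-yl)ethyl]magnesium bromide (not isolated) | Br[Mg]CCc1ccoc1 | intermediate
5 | 5-(furan-3-yl)-2-methylpent-1-en-3-ol (racemic) | CC(=C)C(O)CCc1ccoc1 | intermediate
6 | ethyl (4E)-7-(furan-3-yl)-4-methylhept-4-enoate | CCOC(=O)CC/C(C)=C/CCc1ccoc1 | intermediate
7 | (4E)-7-(furan-3-yl)-4-methylhept-4-enal | O=CCC/C(C)=C/CCc1ccoc1 | intermediate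
8 | 3-[(3E,7Z)-8-iodo-4-methylnona-3,7-dien-1-yl]furan | C/C(I)=C/CC/C(C)=C/CCc1ccoc1 | intermediate
9 | (4R)-4-benzyl-3-propanoyl-1,3-oxazolidin-2-one | CCC(=O)N1[C@H](Cc2ccccc2)COC1=O | starting material
10 | sodium (1Z)-1-[(4R)-4-benzyl-2-oxo-1,3-oxazolidin-3-yl]prop-1-en-1-olate (not isolated) | [Na+].C/C=C(\[O-])N1[C@H](Cc2ccccc2)COC1=O | intermediate
11 | (4R)-4-benzyl-3-[(2S)-2-methylpent-4-enoyl]-1,3-oxazolidin-2-one | C=CC[C@H](C)C(=O)N1[C@H](Cc2ccccc2)COC1=O | intermediate
12 | (2S)-N-methoxy-N,2-dimethylpent-4-enamide | C=CC[C@H](C)C(=O)N(C)OC | intermediate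
13 | 9-[(4S)-5-[methoxy(methyl)amino]-4-methyl-5-oxopentyl]-9-borabicyclo[3.3.1]nonane (not isolated) | CON(C)C(=O)[C@@H](C)CCCB1C2CCCC1CCC2 | intermediate
14 | (2S,6Z,10E)-13-(furan-3-yl)-N-methoxy-N,2,6,10-tetramethyltrideca-6,10-dienamide | CON(C)C(=O)[C@@H](C)CCC/C(C)=C\CC/C(C)=C/CCc1ccoc1 | intermediate
15 | (2S,6Z,10E)-13-(furan-3-yl)-2,6,10-trimethyltrideca-6,10-dienal | O=C[C@@H](C)CCC/C(C)=C\CC/C(C)=C/CCc1ccoc1 | intermediate
16 | propanoyl chloride | CCC(=O)Cl | starting material
17 | 1-diazobutan-2-one | CCC(=O)C=[N+]=[N-] | intermediate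
18 | 1-diazo-1-lithiobutan-2-one (not isolated) | [Li]C(=[N+]=[N-])C(=O)CC | intermediate
19 | lithium (6S,10Z,14E)-4-diazo-17-(furan-3-yl)-6,10,14-trimethyl-3-oxoheptadeca-10,14-dien-5-olate (both C-5 epimers; not isolated) | [Li+].CCC(=O)C(=[N+]=[N-])C([O-])[C@@H](C)CCC/C(C)=C\CC/C(C)=C/CCc1ccoc1 | intermediate
20 | (6S,10Z,14E)-4-diazo-17-(furan-3-yl)-6,10,14-trimethyl-3-oxoheptadeca-10,14-dien-5-yl 4-nitrophenyl carbonate (both C-5 epimers) | CCC(=O)C(=[N+]=[N-])C(OC(=O)Oc1ccc(cc1)[N+](=O)[O-])[C@@H](C)CCC/C(C)=C\CC/C(C)=C/CCc1ccoc1 | intermediate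
21 | (4Z,6S,10Z,14E)-17-(furan-3-yl)-6,10,14-trimethyl-3-oxoheptadeca-4,10,14-trien-4-yl 4-nitrophenyl carbonate (not isolated) | CCC(=O)/C(OC(=O)Oc1ccc(cc1)[N+](=O)[O-])=C/[C@@H](C)CCC/C(C)=C\CC/C(C)=C/CCc1ccoc1 | intermediate
22 | (5Z)-5-[(2S,6Z,10E)-13-(furan-3-yl)-2,6,10-trimethyltrideca-6,10-dien-1-ylidene]-4-hydroxy-3-methylfuran-2(5H)-one | CC1=C(O)/C(=C/[C@@H](C)CCC/C(C)=C\CC/C(C)=C/CCc2ccoc2)OC1=O | target

**Step count**
Total step count: 12.
Longest linear sequence: 9 steps (steps 1, 2, 3, 4, 5, 8, 9, 11, 12; 1 → 2 → 5 → 6 → 7 → 8 → 14 → 15 → 20 → 22).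

**Steps most likely to fail**

1. Step 12 (proposed new method). What may go wrong:
- a 1,2-hydride shift in the carbene may compete with the carbonate shift;
- the enolate may close through oxygen, giving a cyclic enol carbonate, instead of through carbon;
- slow γ-deprotonation of the enone may erode the configuration of the chain stereocentre.

Fallback with known chemistry, setting out from 15 and returning at 22: 4-methoxy-3-methylfuran-2(5H)-one (taken as the commercial methyl ether of 3-methyltetronic acid) is deprotonated at C-5 with LiN(i-Pr)2 in THF at −78 °C to 5-lithio-4-methoxy-3-methylfuran-2(5H)-one F1. F1 should add to 15 to give the hydroxyalkyl tetronate F2 as a mixture of carbinol epimers. MsCl/Et3N should give the mesylate F3, which DBU should eliminate by the E1cB path to the (Z)-ylidene methyl tetronate F4, both epimers converging. n-PrSLi in DMF should then cleave the enol methyl ether to 22.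

2. Step 11. What may go wrong:
- deprotonation of 17 at the ethyl group instead of the diazo carbon;
- retro-aldol cleavage of the aldolate before it is acylated;
- enolisation of 15 with loss of configuration.

Fallback without diazo chemistry, setting out from 15 and returning at 21: Horner–Wadsworth–Emmons reaction with diethyl (2-oxobutyl)phosphonate (LiCl, i-Pr2NEt, MeCN) should give the (E)-enone F5. Weitz–Scheffer epoxidation (t-BuOOH, DBU, CH2Cl2), which touches only the electron-poor alkene, should give the trans-epoxy ketone F6. Insertion of CO2 (LiBr cat., 1 atm, NMP, 60 °C) should give the cyclic carbonate F7. Et3N with 4-nitrophenyl chloroformate in CH2Cl2 should open F7 by β-elimination with loss of CO2 and acylate the enolate oxygen to give 21, which is carried on under the second set of conditions of step 12.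

3. Step 5. What may go wrong:
- incomplete iodination of the ylide, which leads to the iodine-free alkene;
- erosion of the (Z) selectivity in the olefination.

Fallback, setting out from 7 and returning at 14: Corey–Fuchs dibromo-olefination (CBr4, PPh3, CH2Cl2, 0 °C) should give the 1,1-dibromoalkene F8. Pd-catalysed Negishi monomethylation (Me2Zn, Pd(t-Bu3P)2 cat., THF), which is known to take place at the bromine trans to the chain, should give the (Z)-bromide F9. F9 replaces 8 in step 8 to give 14.

**Further compounds**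
F1 | step 12 | 5-lithio-4-methoxy-3-methylfuran-2(5H)-one | COC1=C(C)C(=O)OC1[Li]
F2 | step 12 | 5-[(2S,6Z,10E)-13-(furan-3-yl)-1-hydroxy-2,6,10-trimethyltrideca-6,10-dien-1-yl]-4-methoxy-3-methylfuran-2(5H)-one (mixture of epimers at the two new centres) | COC1=C(C)C(=O)OC1C(O)[C@@H](C)CCC/C(C)=C\CC/C(C)=C/CCc1ccoc1
F3 | step 12 | (2S,6Z,10E)-13-(furan-3-yl)-1-(3-methoxy-4-methyl-5-oxo-2,5-dihydrofuran-2-yl)-2,6,10-trimethyltrideca-6,10-dien-1-yl methanesulfonate (mixture of epimers) | COC1=C(C)C(=O)OC1C(OS(C)(=O)=O)[C@@H](C)CCC/C(C)=C\CC/C(C)=C/CCc1ccoc1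
F4 | step 12 | (5Z)-5-[(2S,6Z,10E)-13-(furan-3-yl)-2,6,10-trimethyltrideca-6,10-dien-1-ylidene]-4-methoxy-3-methylfuran-2(5H)-one | COC1=C(C)C(=O)O/C1=C\[C@@H](C)CCC/C(C)=C\CC/C(C)=C/CCc1ccoc1
F5 | step 11 | (4E,6S,10Z,14E)-17-(furan-3-yl)-6,10,14-trimethylheptadeca-4,10,14-trien-3-one | CCC(=O)/C=C/[C@@H](C)CCC/C(C)=C\CC/C(C)=C/CCc1ccoc1
F6 | step 11 | 1-{3-[(2S,6Z,10E)-13-(furan-3-yl)-6,10-dimethyltrideca-6,10-dien-2-yl]oxiran-2-yl}propan-1-one (trans-epoxide, both diastereomers) | CCC(=O)C1OC1[C@@H](C)CCC/C(C)=C\CC/C(C)=C/CCc1ccoc1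
F7 | step 11 | 4-[(2S,6Z,10E)-13-(furan-3-yl)-6,10-dimethyltrideca-6,10-dien-2-yl]-5-propanoyl-1,3-dioxolan-2-one (diastereomer mixture) | CCC(=O)C1OC(=O)OC1[C@@H](C)CCC/C(C)=C\CC/C(C)=C/CCc1ccoc1
F8 | step 5 | 3-[(3E)-8,8-dibromo-4-methylocta-3,7-dien-1-yl]furan | BrC(Br)=CCC/C(C)=C/CCc1ccoc1
F9 | step 5 | 3-[(3E,7Z)-8-bromo-4-methylnona-3,7-dien-1-yl]furan | C/C(Br)=C/CC/C(C)=C/CCc1ccoc1
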